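**Plan**
1. Retrosynthetic cuts, in order: the twenty O–benzyl bonds and one C8–Br cap on unit 4; C4–C4a of unit 2; C4(unit 2)–C8(unit 3); O1–C2 of unit 2; C4(unit 1)–ring A(unit 2); and C4(unit 3)–C6(unit 4).
2. Enabling feature: with C4–C4a of unit 2 open, ring A of unit 2 is a 3,5-dibenzyloxyphenyl ether carrying C4 of unit 1 para to O1, so the two carbons ortho to O1 are interchangeable. C4 of unit 2 carries C8 of unit 3, whose ring A oxygens (O1, O5, O7) stabilise a cation at that carbon.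
3. Forward order: all rings of units 1, 3 and 4 come intact from the two epicatechin enantiomers. The lower dimer is made by a halogen-capped Friedel–Crafts coupling (I on C8 of unit 3, Br on C8 of unit 4). The upper half comes from capture of the unit 1 cation by C3-symmetric phloroglucinol, steric differentiation of the para oxygen, and opening of a cis-glycidate.
4. The halves are joined by adding the C8-magnesiated lower dimer to the upper aldehyde. Ring C of unit 2 is the only ring built and it closes last, before one global hydrogenolysis.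
5. Stereochemistry: C2/C3 of units 1 and 3 come from (−)-epicatechin and those of unit 4 from (+)-epicatechin. C4 of units 1 and 3 is set by attack anti to 3-OBn. C2/C3 of unit 2 come from a Jacobsen–Katsuki epoxidation followed by SN2 inversion at the benzylic carbon, and C4 of unit 2 is set in the closure, anti to 3-OBn.

Key step: step 19

Assumption: the SMILES is read literally. Units 1 and 3 are (2R,3R)-epicatechin with 4β bonds, units 2 and 4 are (2S,3S)-ent-epicatechin, and unit 2 has a 4α bond, so all three interflavan bonds are 3,4-trans. Flavan numbering is used for unit 2 in its open-chain precursors as well.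

Step 1
Reactants: 1 (−)-epicatechin
Product: 2 5,7,3',4'-tetra-O-benzyl-(−)-epicatechin
Conditions: BnBr (4.5 equiv), K2CO3, DMF, argon, 0 °C → rt
Reagents that add atoms: benzyl bromide, BrCc1ccccc1
Why: Williamson etherification in which K2CO3 deprotonates only the four phenols, so the C3 alcohol stays free, while the inert atmosphere and low temperature hold back base-induced epimerisation at C2.

Step 2
Reactants: 2 5,7,3',4'-tetra-O-benzyl-(−)-epicatechin
Product: 3 3,5,7,3',4'-penta-O-benzyl-(−)-epicatechin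
Conditions: NaH, BnBr, Bu4NI (cat.), THF–DMF, 0 °C → rt
Reagents that add atoms: benzyl bromide, BrCc1ccccc1
Why: Williamson etherification of the secondary alkoxide; with all phenols masked no quinone methide can form, so C2 and C3 keep their configuration.

Step 3
Reactants: 3 penta-O-benzyl-(−)-epicatechin
Product: 4 penta-O-benzyl-4β-(2-ethoxyethoxy)epicatechin
Conditions: DDQ (2 equiv), 2-ethoxyethanol (5 equiv), CH2Cl2, rt
Reagents that add atoms: 2-ethoxyethanol, CCOCCO
Why: Oxidative benzylic C–H etherification in which DDQ abstracts hydride from C4, the only methylene activated by the ring A oxygens, and the alcohol adds to the cation anti to 3-OBn, installing a leaving group whose configuration has no later consequence.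

Step 4
Reactants: 4 penta-O-benzyl-4β-(2-ethoxyethoxy)epicatechin
Product: 5 8-iodo-penta-O-benzyl-4β-(2-ethoxyethoxy)epicatechin
Conditions: N-iodosuccinimide (1.0 equiv), CH2Cl2, dark, −20 → 0 °C
Reagents that add atoms: N-iodosuccinimide, O=C1CCC(=O)N1I
Why: Electrophilic aromatic iodination that should follow the known C8-selective NBS bromination of 5,7-di-O-benzylflavans, because C6 lies between two benzyloxy groups and the B rings are far less activated.

Step 5
Reactants: 6 (+)-epicatechin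
Product: 7 5,7,3',4'-tetra-O-benzyl-(+)-epicatechin
Conditions: BnBr (4.5 equiv), K2CO3, DMF, argon, 0 °C → rt
Reagents that add atoms: benzyl bromide, BrCc1ccccc1
Why: Williamson etherification of the four phenols only, as in step 1.

Step 6
Reactants: 7 5,7,3',4'-tetra-O-benzyl-(+)-epicatechin
Product: 8 3,5,7,3',4'-penta-O-benzyl-(+)-epicatechin
Conditions: NaH, BnBr, Bu4NI (cat.), THF–DMF, 0 °C → rt
Reagents that add atoms: benzyl bromide, BrCc1ccccc1
Why: Williamson etherification of the C3 alkoxide, as in step 2, leaving no acidic proton for the later magnesiation.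

Step 7
Reactants: 8 penta-O-benzyl-(+)-epicatechin
Product: 9 8-bromo-penta-O-benzyl-(+)-epicatechin
Conditions: NBS (1.0 equiv), CH2Cl2, −78 → 0 °C
Reagents that add atoms: N-bromosuccinimide, O=C1CCC(=O)N1Br
Why: Electrophilic aromatic bromination at C8, the most nucleophilic ring A carbon of benzylated flavan-3-ols, which leaves C6 as the only open ring A position.

Step 8
Reactants: 5 8-iodo electrophile; 9 8-bromo nucleophile (2 equiv)
Product: 10 lower dimer, deca-O-benzyl 8-iodoepicatechin-(4β→6)-8-bromo-ent-epicatechin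
Conditions: BF3·OEt2 (0.5 equiv), CH2Cl2, slow addition of 5, −78 → −30 °C
Reagents that add atoms: none
Why: Friedel–Crafts alkylation by a flavan-4-yl cation under halogen capping: both C8 positions are blocked, C6 of the excess 9 is less crowded than C6 of 5 or 10 (whose 5-OBn is pushed towards it by the C4 substituent), and attack anti to 3-OBn sets the 4β (3,4-trans) centre.

Step 9
Reactants: 4 penta-O-benzyl-4β-(2-ethoxyethoxy)epicatechin; 11 phloroglucinol (5 equiv)
Product: 12 penta-O-benzylepicatechin-(4β→2)-phloroglucinol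
Conditions: BF3·OEt2 (0.5 equiv), THF–CH2Cl2, slow addition of 4, −20 → 0 °C
Reagents that add atoms: none
Why: This is the cation capture that underlies phloroglucinolysis of proanthocyanidins: the three ring carbons of phloroglucinol are equivalent so no regiochemical question arises, the excess suppresses double alkylation and self-condensation of 4, and attack anti to 3-OBn sets 4β.

Step 10
Reactants: 12 penta-O-benzylepicatechin-(4β→2)-phloroglucinol
Product: 13 mono-TIPS ether of 12 at the hydroxyl para to the flavanyl group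
Conditions: iPr3SiCl (1.0 equiv), imidazole, DMF, −20 → 0 °C
Reagents that add atoms: triisopropylsilyl chloride, CC(C)[Si](Cl)(C(C)C)C(C)C
Why: Sterically governed silylation, since the para hydroxyl has two free neighbouring positions whereas each of the other two is flanked by the bulky flavan-4-yl group, so the large chlorosilane should take the para oxygen.

Step 11
Reactants: 13 para-TIPS ether
Product: 14 di-O-benzyl para-TIPS ether
Conditions: BnBr (3 equiv), K2CO3, Bu4NI (cat.), DMF, rt → 40 °C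
Reagents that add atoms: benzyl bromide, BrCc1ccccc1
Why: Williamson etherification of the two remaining phenols; the aryl TIPS ether is the most base-stable of the common silyl ethers and should survive carbonate.

Step 12
Reactants: 14 di-O-benzyl para-TIPS ether
Product: 15 upper phenol, 3,5-dibenzyloxy-4-(penta-O-benzylepicatechin-4β-yl)phenol
Conditions: Bu4NF, AcOH (1:1, 1.2 equiv), THF, 0 °C
Reagents that add atoms: none
Why: Fluoride-induced desilylation driven by Si–F bond formation, with acetic acid buffering the phenoxide and the benzyl ethers inert.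

Step 13
Reactants: 16 3,4-dibenzyloxybenzaldehyde
Product: 17 methyl (Z)-3-(3,4-dibenzyloxyphenyl)acrylate
Conditions: (CF3CH2O)2P(O)CH2CO2Me, KN(SiMe3)2, 18-crown-6, THF, −78 °C
Reagents that add atoms: methyl bis(2,2,2-trifluoroethyl)phosphonoacetate, COC(=O)CP(=O)(OCC(F)(F)F)OCC(F)(F)F
Why: Still–Gennari variant of the Horner–Wadsworth–Emmons olefination, in which the electron-poor phosphonate and the dissociated potassium ion make elimination faster than equilibration of the adducts and so give the Z-alkene from aromatic aldehydes.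

Step 14
Reactants: 17 methyl (Z)-3-(3,4-dibenzyloxyphenyl)acrylate
Product: 18 methyl (2R,3R)-3-(3,4-dibenzyloxyphenyl)oxirane-2-carboxylate (cis)
Conditions: (R,R)-[N,N'-bis(3,5-di-tert-butylsalicylidene)-1,2-cyclohexanediaminato]manganese chloride (5 mol %), 4-phenylpyridine N-oxide (0.25 equiv), aq. NaOCl (pH 11.3), CH2Cl2, 0–4 °C
Reagents that add atoms: sodium hypochlorite, [Na+].[O-]Cl
Why: Jacobsen–Katsuki epoxidation, for which conjugated cis-alkenes such as Z-cinnamates are the best substrate class; the (R,R) catalyst should deliver oxygen to the face that gives the (2R,3R) cis-epoxide, and any trans-epoxide from the stepwise pathway is removed by chromatography.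

Step 15
Reactants: 15 upper phenol; 18 cis-glycidate (1.3 equiv)
Product: 19 methyl (2R,3S)-3-aryloxy-3-(3,4-dibenzyloxyphenyl)-2-hydroxypropanoate (aryl = ring A of 15)
Conditions: Cs2CO3 (0.3 equiv), DMF, 50 °C
Reagents that add atoms: none
Why: Base-catalysed SN2 opening of a 3-arylglycidate at its benzylic carbon by a phenoxide; inversion there with the α-carbon untouched turns the cis-epoxide into the threo ether, which is the 2S,3S (2,3-cis) pattern of ring C of unit 2.

Step 16
Reactants: 19 hydroxy ester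
Product: 20 methyl (2R,3S)-3-aryloxy-2-benzyloxy-3-(3,4-dibenzyloxyphenyl)propanoate
Conditions: BnBr, Ag2O, Bu4NI (cat.), 4 Å molecular sieves, toluene, dark, rt
Reagents that add atoms: benzyl bromide, BrCc1ccccc1
Why: Silver oxide-mediated benzylation, the usual non-basic method for α-hydroxy esters, avoids ester enolate formation and hence α-epimerisation and β-elimination of the aryloxide.

Step 17
Reactants: 20 benzyloxy ester
Product: 21 (2R,3S)-3-aryloxy-2-benzyloxy-3-(3,4-dibenzyloxyphenyl)propanal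
Conditions: iBu2AlH (1.1 equiv), toluene–CH2Cl2, −78 °C; MeOH, aq. potassium sodium tartrate; used crude at once
Reagents that add atoms: none
Why: Partial reduction of an α-alkoxy ester, whose chelated tetrahedral aluminium hemiacetal persists at −78 °C and collapses to the aldehyde only on work-up.

Step 18
Reactants: 10 lower dimer iodide (1.2 equiv); 21 upper aldehyde
Product: 23 seco-tetramer carbinol (C4 epimers), via C8 arylmagnesium chloride 22 (not isolated)
Conditions: 10, iPrMgCl·LiCl (1.15 equiv), THF, −20 → 0 °C; then 21, −78 → −30 °C; aq. NH4Cl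
Reagents that add atoms: none
Why: Iodine–magnesium exchange is far faster than bromine–magnesium exchange, so only C8 of unit 3 is metalated, and Grignard 1,2-addition to the aldehyde at low temperature should outrun enolisation; the carbinol configuration does not matter because step 19 erases it.

Step 19
Reactants: 23 seco-tetramer carbinol
Product: 24 eicosa-O-benzyl tetramer with bromine at C8 of unit 4
Conditions: BF3·OEt2 (0.5 equiv), 4 Å molecular sieves, CH2Cl2 (2 mM), −78 → −40 °C; then Et3N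
Reagents that add atoms: none
Why: BF3 binds the C4 hydroxyl of either epimer and ionisation gives one planar benzylic cation delocalised into ring A of unit 3 through O1, O7 (ortho to C8) and O5 (para to C8); a carbon ortho to O1 on the unit 2 aryl ether, itself ortho or para to three oxygens, attacks it and loss of the ring proton restores aromaticity, forming C4–C4a. The closest known reactions are the acid-induced cycloalkylation of 3-aryloxy-1-arylpropan-1-ols to 4-arylchromans and the capture of flavan-4-yl cations by phloroglucinol-type rings. Ring C of unit 2 (O1, C2, C3, C4, C4a, C8a) closes as a six-membered ring, exo with respect to the departing C–O bond and endo with respect to the attacking arene π bond. The new stereocentre C4 is controlled by C2 and C3: in the half-chair transition state ring B sits equatorial at C2, 3-OBn is axial, and the unit 3 arene takes the quasi-axial position anti to 3-OBn, which also keeps it away from the neighbouring 5-OBn group, so the 3,4-trans (4α) isomer should result. No regiochemical choice exists, because unit 1 is para to O1 and rotation about the O1–aryl bond interchanges the two ortho carbons, so either closure gives the same 4→6 and 4→8 connectivity. Chemoselectivity rests on the much easier ionisation of the trioxygenated benzylic carbinol compared with the C2–O1 benzylic ether and the existing interflavan bonds at −78 °C, and high dilution disfavours intermolecular attack by C6 or C8 of unit 1.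

Step 20
Reactants: 24 eicosa-O-benzyl tetramer bromide
Product: 25 CNP0120618.2
Conditions: H2 (1 atm), Pd(OH)2/C, Et3N (1.5 equiv), THF–MeOH–H2O, rt
Reagents that add atoms: none
Why: Catalytic hydrogenolysis cleaves the twenty O–benzyl bonds and the C8–Br bond, triethylamine takes up the HBr that would otherwise cleave the acid-labile interflavan bonds, and the ring C C2–O1 bonds are known to survive such deprotections of benzylated procyanidins.

**Compound list**
1 | (−)-epicatechin, (2R,3R) | Oc1cc(O)c2c(c1)O[C@H](c1ccc(O)c(O)c1)[C@H](O)C2 | starting material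
2 | 5,7,3',4'-tetra-O-benzyl-(−)-epicatechin | c1c(OCc9ccccc9)cc(OCc9ccccc9)c2c1O[C@H](c7ccc(OCc9ccccc9)c(OCc9ccccc9)c7)[C@H](O)C2 | intermediate
3 | 3,5,7,3',4'-penta-O-benzyl-(−)-epicatechin | c1c(OCc9ccccc9)cc(OCc9ccccc9)c2c1O[C@H](c7ccc(OCc9ccccc9)c(OCc9ccccc9)c7)[C@H](OCc9ccccc9)C2 | intermediate
4 | penta-O-benzyl-4β-(2-ethoxyethoxy)epicatechin (3,4-trans) | c1c(OCc9ccccc9)cc(OCc9ccccc9)c2c1O[C@H](c7ccc(OCc9ccccc9)c(OCc9ccccc9)c7)[C@H](OCc9ccccc9)[C@H]2OCCOCC | intermediate
5 | 8-iodo-penta-O-benzyl-4β-(2-ethoxyethoxy)epicatechin | Ic1c(OCc9ccccc9)cc(OCc9ccccc9)c2c1O[C@H](c7ccc(OCc9ccccc9)c(OCc9ccccc9)c7)[C@H](OCc9ccccc9)[C@H]2OCCOCC | intermediate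
6 | (+)-epicatechin (ent-epicatechin), (2S,3S) | Oc1cc(O)c2c(c1)O[C@@H](c1ccc(O)c(O)c1)[C@@H](O)C2 | starting material
7 | 5,7,3',4'-tetra-O-benzyl-(+)-epicatechin | c1c(OCc9ccccc9)cc(OCc9ccccc9)c2c1O[C@@H](c7ccc(OCc9ccccc9)c(OCc9ccccc9)c7)[C@@H](O)C2 | intermediate
8 | 3,5,7,3',4'-penta-O-benzyl-(+)-epicatechin | c1c(OCc9ccccc9)cc(OCc9ccccc9)c2c1O[C@@H](c7ccc(OCc9ccccc9)c(OCc9ccccc9)c7)[C@@H](OCc9ccccc9)C2 | intermediate
9 | 8-bromo-penta-O-benzyl-(+)-epicatechin | Brc1c(OCc9ccccc9)cc(OCc9ccccc9)c2c1O[C@@H](c7ccc(OCc9ccccc9)c(OCc9ccccc9)c7)[C@@H](OCc9ccccc9)C2 | intermediate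
10 | lower dimer, deca-O-benzyl 8-iodoepicatechin-(4β→6)-8-bromo-ent-epicatechin | Ic1c(OCc9ccccc9)cc(OCc9ccccc9)c3c1O[C@H](c7ccc(OCc9ccccc9)c(OCc9ccccc9)c7)[C@H](OCc9ccccc9)[C@H]3c1c(OCc9ccccc9)c(Br)c3c(c1OCc9ccccc9)C[C@H](OCc9ccccc9)[C@H](c7ccc(OCc9ccccc9)c(OCc9ccccc9)c7)O3 | intermediate
11 | phloroglucinol | Oc1cc(O)cc(O)c1 | starting material
12 | penta-O-benzylepicatechin-(4β→2)-phloroglucinol | c1c(OCc9ccccc9)cc(OCc9ccccc9)c2c1O[C@H](c7ccc(OCc9ccccc9)c(OCc9ccccc9)c7)[C@H](OCc9ccccc9)[C@H]2c1c(O)cc(O)cc1O | intermediate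
13 | 12 silylated (TIPS) at the hydroxyl para to the flavanyl group | c1c(OCc9ccccc9)cc(OCc9ccccc9)c2c1O[C@H](c7ccc(OCc9ccccc9)c(OCc9ccccc9)c7)[C@H](OCc9ccccc9)[C@H]2c1c(O)cc(O[Si](C(C)C)(C(C)C)C(C)C)cc1O | intermediate
14 | 13 benzylated at both remaining phenols | c1c(OCc9ccccc9)cc(OCc9ccccc9)c2c1O[C@H](c7ccc(OCc9ccccc9)c(OCc9ccccc9)c7)[C@H](OCc9ccccc9)[C@H]2c1c(OCc9ccccc9)cc(O[Si](C(C)C)(C(C)C)C(C)C)cc1OCc9ccccc9 | intermediate
15 | upper phenol, 3,5-dibenzyloxy-4-(penta-O-benzylepicatechin-4β-yl)phenol | c1c(OCc9ccccc9)cc(OCc9ccccc9)c2c1O[C@H](c7ccc(OCc9ccccc9)c(OCc9ccccc9)c7)[C@H](OCc9ccccc9)[C@H]2c1c(OCc9ccccc9)cc(O)cc1OCc9ccccc9 | intermediate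
16 | 3,4-dibenzyloxybenzaldehyde | O=Cc1ccc(OCc9ccccc9)c(OCc9ccccc9)c1 | starting material
17 | methyl (Z)-3-(3,4-dibenzyloxyphenyl)acrylate | COC(=O)/C=C\c7ccc(OCc9ccccc9)c(OCc9ccccc9)c7 | intermediate
18 | methyl (2R,3R)-3-(3,4-dibenzyloxyphenyl)oxirane-2-carboxylate (cis) | COC(=O)[C@@H]1O[C@@H]1c7ccc(OCc9ccccc9)c(OCc9ccccc9)c7 | intermediate
19 | methyl (2R,3S)-3-aryloxy-3-(3,4-dibenzyloxyphenyl)-2-hydroxypropanoate, aryl = ring A of 15 | c1c(OCc9ccccc9)cc(OCc9ccccc9)c2c1O[C@H](c7ccc(OCc9ccccc9)c(OCc9ccccc9)c7)[C@H](OCc9ccccc9)[C@H]2c1c(OCc9ccccc9)cc(cc1OCc9ccccc9)O[C@@H](c7ccc(OCc9ccccc9)c(OCc9ccccc9)c7)[C@@H](O)C(=O)OC | intermediate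
20 | 2-O-benzyl ether of 19 | c1c(OCc9ccccc9)cc(OCc9ccccc9)c2c1O[C@H](c7ccc(OCc9ccccc9)c(OCc9ccccc9)c7)[C@H](OCc9ccccc9)[C@H]2c1c(OCc9ccccc9)cc(cc1OCc9ccccc9)O[C@@H](c7ccc(OCc9ccccc9)c(OCc9ccccc9)c7)[C@@H](OCc9ccccc9)C(=O)OC | intermediate
21 | upper aldehyde, (2R,3S)-3-aryloxy-2-benzyloxy-3-(3,4-dibenzyloxyphenyl)propanal | c1c(OCc9ccccc9)cc(OCc9ccccc9)c2c1O[C@H](c7ccc(OCc9ccccc9)c(OCc9ccccc9)c7)[C@H](OCc9ccccc9)[C@H]2c1c(OCc9ccccc9)cc(cc1OCc9ccccc9)O[C@@H](c7ccc(OCc9ccccc9)c(OCc9ccccc9)c7)[C@@H](OCc9ccccc9)C=O | intermediate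
22 | C8 (unit 3) arylmagnesium chloride of the lower dimer, bromine at C8 of unit 4 retained | Cl[Mg]c1c(OCc9ccccc9)cc(OCc9ccccc9)c3c1O[C@H](c7ccc(OCc9ccccc9)c(OCc9ccccc9)c7)[C@H](OCc9ccccc9)[C@H]3c1c(OCc9ccccc9)c(Br)c3c(c1OCc9ccccc9)C[C@H](OCc9ccccc9)[C@H](c7ccc(OCc9ccccc9)c(OCc9ccccc9)c7)O3 | intermediate
23 | seco-tetramer carbinol, ring C of unit 2 open between C4 and C4a, C4–OH as epimer mixture | c1c(OCc9ccccc9)cc(OCc9ccccc9)c2c1O[C@H](c7ccc(OCc9ccccc9)c(OCc9ccccc9)c7)[C@H](OCc9ccccc9)[C@H]2c1c(OCc9ccccc9)cc(cc1OCc9ccccc9)O[C@@H](c7ccc(OCc9ccccc9)c(OCc9ccccc9)c7)[C@@H](OCc9ccccc9)C(O)c1c(OCc9ccccc9)cc(OCc9ccccc9)c3c1O[C@H](c7ccc(OCc9ccccc9)c(OCc9ccccc9)c7)[C@H](OCc9ccccc9)[C@H]3c1c(OCc9ccccc9)c(Br)c3c(c1OCc9ccccc9)C[C@H](OCc9ccccc9)[C@H](c7ccc(OCc9ccccc9)c(OCc9ccccc9)c7)O3 | intermediate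
24 | eicosa-O-benzyl tetramer with bromine at C8 of unit 4 | c1c(OCc9ccccc9)cc(OCc9ccccc9)c2c1O[C@H](c7ccc(OCc9ccccc9)c(OCc9ccccc9)c7)[C@H](OCc9ccccc9)[C@H]2c1c(OCc9ccccc9)cc2c(c1OCc9ccccc9)[C@@H](c1c(OCc9ccccc9)cc(OCc9ccccc9)c3c1O[C@H](c7ccc(OCc9ccccc9)c(OCc9ccccc9)c7)[C@H](OCc9ccccc9)[C@H]3c1c(OCc9ccccc9)c(Br)c3c(c1OCc9ccccc9)C[C@H](OCc9ccccc9)[C@H](c7ccc(OCc9ccccc9)c(OCc9ccccc9)c7)O3)[C@H](OCc9ccccc9)[C@H](c7ccc(OCc9ccccc9)c(OCc9ccccc9)c7)O2 | intermediate
25 | CNP0120618.2 | Oc1cc(O)c2c(c1)O[C@H](c1ccc(O)c(O)c1)[C@H](O)[C@H]2c1c(O)cc2c(c1O)[C@@H](c1c(O)cc(O)c3c1O[C@H](c1ccc(O)c(O)c1)[C@H](O)[C@H]3c1c(O)cc3c(c1O)C[C@H](O)[C@H](c1ccc(O)c(O)c1)O3)[C@H](O)[C@H](c1ccc(O)c(O)c1)O2 | target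

**Step count**
Total step count: 20.
Longest linear sequence: 13 steps (1, 2, 3, 9, 10, 11, 12, 15, 16, 17, 18, 19, 20).

**Steps most likely to fail**

Step 19 (ring C closure). Four processes could compete with closure:
- the cation may lose the C3 proton (elimination to an enol ether);
- the C2–O1 benzylic ether may ionise and the chain fragment;
- intermolecular alkylation may occur at ring A of unit 1;
- the facial selectivity at C4 may be poor in this crowded setting.

The fallback sets out from 4, 9 and 10 and comes back at 25. Ring C of unit 2 is then taken from (+)-epicatechin instead of being built.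
- The cation from 4 (BF3·OEt2, CH2Cl2, −78 °C) is captured by C6 of 9 to give the upper dimer bromide F1.
- DDQ and 2-ethoxyethanol oxidise its only benzylic methylene, C4 of unit 2, to the 4α-(2-ethoxyethoxy) upper dimer F2.
- Iodine–magnesium exchange on 10 followed by methanol gives the C8–H lower dimer F3.
- BF3·OEt2-promoted coupling of F2 with F3 at C8 of unit 3 gives the dibromo eicosa-O-benzyl tetramer F4.
- The hydrogenolysis conditions of step 20, with more Et3N, turn F4 into 25.

Step 18 (union of the halves). The basic aryl Grignard reagent may enolise the aldehyde, which would be followed by β-elimination of the aryloxide. The doubly ortho-substituted nucleophile may add slowly, and the exchange may be incomplete. The fallback sets out from 21 and 10 and comes back at 24. It uses no carbanion and reverses the order of the two bond formations at C4.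
- Compound 21 is treated with BF3·OEt2 in CH2Cl2 at −78 °C. Either ortho carbon of the ring A ether attacks the activated formyl group, an intramolecular Friedel–Crafts hydroxyalkylation that forms the same C4–C4a bond, to give the flavan-4-ol upper dimer F5.
- In the same flask F5 ionises, and its flavan-4-yl cation is captured anti to 3-OBn by C8 of the C8–H lower dimer F3 (made from 10 as described above), giving 24. This relies on the usual C8 over C6 preference of unit 3.

Step 15 (glycidate opening). The electron-rich benzylic carbon may open by an SN1-like pathway with loss of stereochemical integrity. The SN2 attack on the cis-epoxide may be slow, and prolonged heating with base may cause elimination. The fallback sets out from 16 and 15 and comes back at 21. It forms the ether by Mitsunobu inversion instead.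
- CH2=CHMgBr adds to 16 to give the racemic allylic alcohol F6.
- Sharpless kinetic resolution (Ti(OiPr)4, D-(−)-diisopropyl tartrate, tBuOOH, 4 Å molecular sieves, CH2Cl2, −20 °C) should epoxidise the S alcohol to the anti epoxy alcohol F7.
- Mitsunobu etherification of F7 with 15 (PPh3, DIAD, toluene, 0 °C) inverts the carbinol carbon and gives the aryloxy epoxide F8.
- Dimethylsulfonium methylide (Me3SI, n-BuLi, THF) converts the terminal epoxide into the allylic alcohol F9.
- NaH and BnBr give the benzyl ether F10.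
- Lemieux–Johnson cleavage (OsO4 cat., NaIO4, 2,6-lutidine, dioxane–water) gives 21.

Further compounds
F1 | step 19 | upper dimer bromide, deca-O-benzyl epicatechin-(4β→6)-8-bromo-ent-epicatechin | c1c(OCc9ccccc9)cc(OCc9ccccc9)c2c1O[C@H](c7ccc(OCc9ccccc9)c(OCc9ccccc9)c7)[C@H](OCc9ccccc9)[C@H]2c1c(OCc9ccccc9)c(Br)c2c(c1OCc9ccccc9)C[C@H](OCc9ccccc9)[C@H](c7ccc(OCc9ccccc9)c(OCc9ccccc9)c7)O2
F2 | step 19 | 4α-(2-ethoxyethoxy) upper dimer (leaving group at C4 of unit 2) | c1c(OCc9ccccc9)cc(OCc9ccccc9)c2c1O[C@H](c7ccc(OCc9ccccc9)c(OCc9ccccc9)c7)[C@H](OCc9ccccc9)[C@H]2c1c(OCc9ccccc9)c(Br)c2c(c1OCc9ccccc9)[C@@H](OCCOCC)[C@H](OCc9ccccc9)[C@H](c7ccc(OCc9ccccc9)c(OCc9ccccc9)c7)O2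
F3 | step 19 | C8–H lower dimer, deca-O-benzyl epicatechin-(4β→6)-8-bromo-ent-epicatechin | c1c(OCc9ccccc9)cc(OCc9ccccc9)c3c1O[C@H](c7ccc(OCc9ccccc9)c(OCc9ccccc9)c7)[C@H](OCc9ccccc9)[C@H]3c1c(OCc9ccccc9)c(Br)c3c(c1OCc9ccccc9)C[C@H](OCc9ccccc9)[C@H](c7ccc(OCc9ccccc9)c(OCc9ccccc9)c7)O3
F4 | step 19 | dibromo eicosa-O-benzyl tetramer (Br at C8 of units 2 and 4) | c1c(OCc9ccccc9)cc(OCc9ccccc9)c2c1O[C@H](c7ccc(OCc9ccccc9)c(OCc9ccccc9)c7)[C@H](OCc9ccccc9)[C@H]2c1c(OCc9ccccc9)c(Br)c2c(c1OCc9ccccc9)[C@@H](c1c(OCc9ccccc9)cc(OCc9ccccc9)c3c1O[C@H](c7ccc(OCc9ccccc9)c(OCc9ccccc9)c7)[C@H](OCc9ccccc9)[C@H]3c1c(OCc9ccccc9)c(Br)c3c(c1OCc9ccccc9)C[C@H](OCc9ccccc9)[C@H](c7ccc(OCc9ccccc9)c(OCc9ccccc9)c7)O3)[C@H](OCc9ccccc9)[C@H](c7ccc(OCc9ccccc9)c(OCc9ccccc9)c7)O2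
F5 | step 18 | flavan-4-ol upper dimer, ring C of unit 2 closed, C4–OH as epimer mixture | c1c(OCc9ccccc9)cc(OCc9ccccc9)c2c1O[C@H](c7ccc(OCc9ccccc9)c(OCc9ccccc9)c7)[C@H](OCc9ccccc9)[C@H]2c1c(OCc9ccccc9)cc2c(c1OCc9ccccc9)C(O)[C@H](OCc9ccccc9)[C@H](c7ccc(OCc9ccccc9)c(OCc9ccccc9)c7)O2
F6 | step 15 | racemic 1-(3,4-dibenzyloxyphenyl)prop-2-en-1-ol | C=CC(O)c7ccc(OCc9ccccc9)c(OCc9ccccc9)c7
F7 | step 15 | anti epoxy alcohol, (R)-(3,4-dibenzyloxyphenyl)[(S)-oxiran-2-yl]methanol | O[C@H](c7ccc(OCc9ccccc9)c(OCc9ccccc9)c7)[C@@H]1CO1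
F8 | step 15 | aryloxy epoxide from 15 and F7 | c1c(OCc9ccccc9)cc(OCc9ccccc9)c2c1O[C@H](c7ccc(OCc9ccccc9)c(OCc9ccccc9)c7)[C@H](OCc9ccccc9)[C@H]2c1c(OCc9ccccc9)cc(cc1OCc9ccccc9)O[C@@H](c7ccc(OCc9ccccc9)c(OCc9ccccc9)c7)[C@@H]1CO1
F9 | step 15 | allylic alcohol from F8 | c1c(OCc9ccccc9)cc(OCc9ccccc9)c2c1O[C@H](c7ccc(OCc9ccccc9)c(OCc9ccccc9)c7)[C@H](OCc9ccccc9)[C@H]2c1c(OCc9ccccc9)cc(cc1OCc9ccccc9)O[C@@H](c7ccc(OCc9ccccc9)c(OCc9ccccc9)c7)[C@@H](O)C=C
F10 | step 15 | benzyl ether of F9 | c1c(OCc9ccccc9)cc(OCc9ccccc9)c2c1O[C@H](c7ccc(OCc9ccccc9)c(OCc9ccccc9)c7)[C@H](OCc9ccccc9)[C@H]2c1c(OCc9ccccc9)cc(cc1OCc9ccccc9)O[C@@H](c7ccc(OCc9ccccc9)c(OCc9ccccc9)c7)[C@@H](OCc9ccccc9)C=C
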